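**Assumptions:** The target has no stereocenters, so no stereochemical control is needed. Every phenol is protected as a MOM ether until the last step.

## Retrosynthetic overview
1. Last step: acid-mediated MOM removal and cyclodehydration of a 2'-hydroxyaryl 1,3-diketone closes the pyranone ring (C ring) and gives the flavone.
2. Late coupling: Claisen condensation joins the fully elaborated A-ring α-prenyl aryl ketone (**12**) to methyl 2,4-bis(MOM-oxy)benzoate (**15**, the B-ring piece). The C3-prenyl is carried in on the ketone.
3. Ketone **12** comes from iterated directed ortho-metalation (DoM) of tris-MOM-phloroglucinol: two prenylations, then acylation with a Weinreb amide. The phloroglucinol is made from resorcinol by Ir-catalysed meta C–H borylation and oxidation.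
4. The B-ring ester comes from resorcinol by Kolbe–Schmitt carboxylation. The Weinreb amide comes from 5-bromo-2-methylpent-2-ene.
5. Rings are formed in this order: A ring (aromatic, from resorcinol), then B ring (aromatic, from resorcinol), then C ring (pyranone) last.

## Route

**Step 1**
Reactants: **1** resorcinol
Product: **2** 1,3-bis(methoxymethoxy)benzene
Conditions: NaH, MOMCl, THF/DMF, 0 °C → rt
Reagents that add atoms: MOMCl, COCCl
Why: Williamson-type O-alkylation of the phenoxides gives the bis-MOM ether, which is the 1,3-disubstituted arene needed for the sterically controlled borylation. No stereocenter.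

**Step 2**
Reactants: **2**
Product: **3** 2-[3,5-bis(MOM-oxy)phenyl]-4,4,5,5-tetramethyl-1,3,2-dioxaborolane
Conditions: B2pin2, [Ir(OMe)(cod)]2 (1.5 mol%), dtbpy (3 mol%), THF, 80 °C
Reagents that add atoms: B2pin2, CC1(C)OB(OC1(C)C)B1OC(C)(C)C(C)(C)O1
Why: Ir-catalysed C–H borylation is governed by sterics, so a 1,3-disubstituted arene borylates only at C5, meta to both oxygens. No stereocenter.

**Step 3**
Reactants: **3**
Product: **4** 3,5-bis(methoxymethoxy)phenol
Conditions: 30% H2O2, 2 M NaOH, THF, 0 °C → rt
Reagents that add atoms: H2O2, OO
Why: Oxidative deboronation (C–B to C–OH) under basic conditions that leave the MOM acetals intact, which installs the third, 1,3,5-related oxygen. No stereocenter.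

**Step 4**
Reactants: **4**
Product: **5** 1,3,5-tris(methoxymethoxy)benzene
Conditions: NaH, MOMCl, THF, 0 °C → rt
Reagents that add atoms: MOMCl, COCCl
Why: O-Alkylation of the phenoxide gives a symmetric, triply MOM-directed arene for DoM. No stereocenter.

**Step 5**
Reactants: **5**; **6** prenyl bromide (1-bromo-3-methylbut-2-ene)
Product: **7** 2-prenyl-1,3,5-tris(methoxymethoxy)benzene
Conditions: n-BuLi, THF, 0 °C, 1 h; then **6**, −78 °C → rt
Reagents that add atoms: prenyl bromide, CC(C)=CCBr
Why: Directed ortho-metalation at the carbon flanked by two OMOM groups, then SN2 alkylation of the aryllithium at the primary allylic carbon, which gives the linear prenyl group. No stereocenter.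

**Step 6**
Reactants: **7**; **6**
Product: **8** 2,4-diprenyl-1,3,5-tris(methoxymethoxy)benzene
Conditions: n-BuLi, THF, 0 °C, 1 h; then **6**, −78 °C → rt
Reagents that add atoms: prenyl bromide, CC(C)=CCBr
Why: A second DoM at the other doubly flanked carbon (C4 and C6 are equivalent by symmetry) followed by SN2 prenylation. This leaves one ring C–H for acylation, and the oxygen between the two prenyls becomes 7-OH. No stereocenter.

**Step 7**
Reactants: **9** 5-bromo-2-methylpent-2-ene
Product: **10** 5-methylhex-4-enoic acid
Conditions: Mg, THF, reflux; then CO2 (s), −78 °C → rt; H3O+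
Reagents that add atoms: CO2, O=C=O
Why: Grignard formation followed by carboxylation adds one carbon and builds the acyl chain that will carry the C3-prenyl. No stereocenter.

**Step 8**
Reactants: **10**
Product: **11** N-methoxy-N,5-dimethylhex-4-enamide (Weinreb amide)
Conditions: CDI, CH2Cl2, rt; then MeNH(OMe)·HCl, rt
Reagents that add atoms: N,O-dimethylhydroxylamine hydrochloride, CNOC.Cl
Why: Carboxylic acid activation as the acyl imidazolide, then aminolysis, gives a Weinreb amide that stops cleanly at the ketone stage in step 9. No stereocenter.

**Step 9**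
Reactants: **8**; **11**
Product: **12** 1-[2,4,6-tris(MOM-oxy)-3,5-bis(3-methylbut-2-enyl)phenyl]-5-methylhex-4-en-1-one
Conditions: n-BuLi, THF, 0 °C, 1 h; then **11**, −78 °C → rt; aq. NH4Cl
Reagents that add atoms: none beyond reactant **11**
Why: DoM at the last free ring carbon, then Weinreb ketone synthesis (addition–elimination without over-addition). This completes the A-ring acyl unit, with the future C3 carbon already carrying the prenyl group. No stereocenter.

**Step 10**
Reactants: **1** resorcinol
Product: **13** 2,4-dihydroxybenzoic acid
Conditions: KHCO3 (sat. aq.), 90 °C, 4 h; then HCl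
Reagents that add atoms: KHCO3 (CO2 source), [K+].OC([O-])=O
Why: Kolbe–Schmitt carboxylation occurs para to one OH and ortho to the other, giving the 2,4-dihydroxybenzoate. No stereocenter.

**Step 11**
Reactants: **13**
Product: **14** methyl 2,4-dihydroxybenzoate
Conditions: MeOH, cat. H2SO4, reflux
Reagents that add atoms: methanol, CO
Why: Fischer esterification; the H-bonded 2-OH is untouched. No stereocenter.

**Step 12**
Reactants: **14**
Product: **15** methyl 2,4-bis(methoxymethoxy)benzoate
Conditions: NaH (2.4 equiv), MOMCl, THF/DMF, 0 °C → rt
Reagents that add atoms: MOMCl, COCCl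
Why: The strong base deprotonates the chelated 2-OH as well as the 4-OH, so both are O-alkylated. This gives the B-ring acyl donor, with the phenols masked so they do not quench the enolate in step 13. No stereocenter.

**Step 13**
Reactants: **12**; **15**
Product: **16** 1-[2,4,6-tris(MOM-oxy)-3,5-diprenylphenyl]-3-[2,4-bis(MOM-oxy)phenyl]-2-prenylpropane-1,3-dione
Conditions: LiHMDS (2.5 equiv), THF, −78 °C → 50 °C; aq. NH4Cl
Reagents that add atoms: none beyond reactant **15**
Why: Crossed Claisen condensation of the lithium enolate of **12** (the only enolizable site) with the non-enolizable ester **15**. The second equivalent of base deprotonates the product diketone and drives the reaction. The new CH stereocenter is a racemic, enolizable carbon that is destroyed in step 14.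

**Step 14**
Reactants: **16**
Product: **17** artelasticin
Conditions: 3 M aq. HCl, MeOH/THF (2:1), 55 °C, 8 h
Reagents that add atoms: none
Why: Acid removes all five MOM acetals, and the freed A-ring 2'-OH cyclodehydrates onto the B-ring carbonyl (6-exo hemiketalization, then dehydration) to give the flavone. The isomeric closure by the B-ring 2'-OH onto the very hindered A-ring carbonyl is disfavoured, and the product keeps the 5-OH···O=C chelation. Prenyl groups tolerate dilute HCl/MeOH. No stereocenter remains, and the target is achiral.

## Compound list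
1 | resorcinol | Oc1cccc(O)c1 | starting material
2 | 1,3-bis(methoxymethoxy)benzene | COCOc1cccc(OCOC)c1 | intermediate
3 | 3,5-bis(MOM-oxy)phenyl-Bpin | COCOc1cc(OCOC)cc(B2OC(C)(C)C(C)(C)O2)c1 | intermediate
4 | 3,5-bis(methoxymethoxy)phenol | COCOc1cc(O)cc(OCOC)c1 | intermediate
5 | 1,3,5-tris(methoxymethoxy)benzene | COCOc1cc(OCOC)cc(OCOC)c1 | intermediate
6 | prenyl bromide | CC(C)=CCBr | starting material
7 | 2-prenyl-1,3,5-tris(MOM-oxy)benzene | CC(C)=CCc1c(OCOC)cc(OCOC)cc1OCOC | intermediate
8 | 2,4-diprenyl-1,3,5-tris(MOM-oxy)benzene | CC(C)=CCc1c(OCOC)c(CC=C(C)C)c(OCOC)cc1OCOC | intermediate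
9 | 5-bromo-2-methylpent-2-ene | CC(C)=CCCBr | starting material
10 | 5-methylhex-4-enoic acid | CC(C)=CCCC(=O)O | intermediate
11 | N-methoxy-N,5-dimethylhex-4-enamide | CC(C)=CCCC(=O)N(C)OC | intermediate
12 | A-ring α-prenyl aryl ketone (tris-MOM, diprenyl) | CC(C)=CCCC(=O)c1c(OCOC)c(CC=C(C)C)c(OCOC)c(CC=C(C)C)c1OCOC | intermediate
13 | 2,4-dihydroxybenzoic acid | OC(=O)c1ccc(O)cc1O | intermediate
14 | methyl 2,4-dihydroxybenzoate | COC(=O)c1ccc(O)cc1O | intermediate
15 | methyl 2,4-bis(MOM-oxy)benzoate | COCOc1ccc(C(=O)OC)c(OCOC)c1 | intermediate
16 | 2-prenyl-1,3-diaryl-propane-1,3-dione (five MOM groups, racemic) | CC(C)=CCC(C(=O)c1c(OCOC)c(CC=C(C)C)c(OCOC)c(CC=C(C)C)c1OCOC)C(=O)c1ccc(OCOC)cc1OCOC | intermediate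
17 | artelasticin | CC(C)=CCc1c(O)c(CC=C(C)C)c2oc(-c3ccc(O)cc3O)c(CC=C(C)C)c(=O)c2c1O | target

## Totals
- Total steps: 14.
- Longest linear sequence: 9 (1 → 2 → 3 → 4 → 5 → 7 → 8 → 12 → 16 → 17, i.e. steps 1–6, 9, 13, 14). This is 9/14 ≈ 0.64 of the total, under two thirds.

## Three steps most likely to fail
1. **Step 13 (Claisen condensation).** The ester is electron-rich and the enolate is bulky, so the yield may be low.
   - Fallback: reverse the roles and use an aldol/oxidation coupling. Make the A-ring aldehyde by DoM/DMF on **8**, add the lithium enolate of 1-[2,4-bis(MOM-oxy)phenyl]-5-methylhex-4-en-1-one (from 2,4-bis(MOM-oxy)acetophenone and prenyl bromide) to it, then oxidize the β-hydroxy ketone (DMP) to diketone **16**.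
2. **Steps 5, 6 and 9 (repeated DoM at increasingly crowded carbons, plus SN2 vs SN2' prenylation).**
   - Fallback: generate the aryllithium by bromination and Br/Li exchange instead of deprotonation. Brominate each arene with NBS, exchange with t-BuLi at −78 °C, then quench with prenyl bromide or Weinreb amide **11**.
3. **Step 14 (global MOM removal plus cyclodehydration).** Acid could cause incomplete closure, prenyl cyclization to chromans, or closure to the wrong regioisomer.
   - Fallback: split the end-game. Remove the MOM groups non-protically (ZnBr2, n-PrSH, CH2Cl2, rt), then close the ring under Mitsunobu cyclodehydration (PPh3, DIAD, THF) instead of Brønsted acid.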